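**Plan** (coumarin numbering, side-chain carbons primed)

- Retrosynthesis: the lactone bond O1–C2 and the C3=C4 double bond are cut first (Z-selective olefination, then lactonisation). The C3–C1' bond is cut next, back to a phosphonoacetate and a bis-epoxy iodide. The ring A bonds C5–C6 and C4a–C8a are cut last.
- Enabling feature: ring A carries oxygen on C7 and C8a in a 1,3-relationship, the quaternary carbon on C6 and carbon C4 on C4a. It is therefore a 5-substituted 2,4-dihydroxybenzoate, the sum of a 1,3-dioxygenated diene (a masked β-keto ester) and a propiolate.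
- Forward, ring A: a β-keto ester already carrying the 1,1-dimethylallyl group is converted into its bis(silyloxy) diene and annulated with methyl propiolate. The resorcylate is then turned into a bis-silylated salicylaldehyde.
- Forward, side chain and pyranone: nerol is converted separately into a bis-epoxy iodide and joined to a phosphonoacetate. Olefination with the aldehyde and desilylation close the pyranone ring last.
- Stereochemistry: C2' and C3' come from Sharpless epoxidation of the Z-allylic alcohol nerol with L-(+)-tartrate (cis oxirane, 2S,3R). C6' comes from Shi epoxidation with the D-fructose-derived ketone (R). No later step touches either oxirane.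

Key step: step 5

Remark on the chemistry: 7 is expected as an E/Z mixture whose geometry is erased in step 4, and 21 as both epimers at the phosphorus-bearing carbon, which becomes sp2 in step 13. Neither affects the outcome.

**Route**

Step 1
Reactants: 1 methyl 3,3-dimethylpent-4-enoate
Product: 2 3,3-dimethylpent-4-enoic acid
Conditions: LiOH·H2O, THF/MeOH/H2O, 40 °C; then 1 M HCl
Reagents that add atoms: lithium hydroxide, [Li+].[OH-]
Why: Saponification of a methyl ester by hydroxide (acyl–oxygen cleavage) should be clean, since the isolated terminal alkene is inert to aqueous base.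

Step 2
Reactants: 2 3,3-dimethylpent-4-enoic acid; 3 potassium methyl malonate
Product: 6 methyl 5,5-dimethyl-3-oxohept-6-enoate, via acyl imidazole 4 (not isolated), via acylmalonic half ester 5 (not isolated)
Conditions: 1,1'-carbonyldiimidazole, THF, rt; then 3, MgCl2, Et3N, MeCN, rt → 45 °C; 1 M HCl work-up
Reagents that add atoms: none
Why: In this Masamune–Brooks acylation the acyl imidazole should C-acylate the magnesium enolate of the malonate half ester, and the acylmalonate then loses CO2 to give the β-keto ester without self-condensation.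

Step 3
Reactants: 6 methyl 5,5-dimethyl-3-oxohept-6-enoate
Product: 7 methyl 5,5-dimethyl-3-(trimethylsilyloxy)hepta-2,6-dienoate
Conditions: Me3SiCl, Et3N, toluene, rt; filtration under argon
Reagents that add atoms: chlorotrimethylsilane, C[Si](C)(C)Cl
Why: O-Silylation of the enolisable β-keto ester with a silyl chloride and an amine base is the standard first stage of bis(silyloxy)diene synthesis and should give the 3-silyloxy enoate.

Step 4
Reactants: 7 methyl 5,5-dimethyl-3-(trimethylsilyloxy)hepta-2,6-dienoate
Product: 8 (1Z,3Z)-1-methoxy-5,5-dimethyl-1,3-bis(trimethylsilyloxy)hepta-1,3,6-triene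
Conditions: LiN(i-Pr)2, THF, −78 °C; then Me3SiCl, −78 °C → rt; hexane trituration, used crude
Reagents that add atoms: chlorotrimethylsilane, C[Si](C)(C)Cl
Why: γ-Deprotonation of the vinylogous ester should give the extended dienolate, which the silyl chloride traps on oxygen, and the bulky quaternary group is expected to lie cis to the silyloxy group (3Z), i.e. on the outside of the s-cis diene.

Step 5
Reactants: 8 (1Z,3Z)-1-methoxy-5,5-dimethyl-1,3-bis(trimethylsilyloxy)hepta-1,3,6-triene; 9 methyl propiolate
Product: 12 methyl 2,4-dihydroxy-5-(2-methylbut-3-en-2-yl)benzoate, via cyclohexadiene cycloadduct 10 (not isolated), via monosilylated resorcylate 11 (not isolated)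
Conditions: toluene, 20 → 90 °C, sealed tube; then MeOH, pyridinium p-toluenesulfonate (cat.), rt
Reagents that add atoms: none
Why: The electron-rich 1,3-dioxygenated diene and the electron-poor alkyne should combine in a concerted but asynchronous normal-demand Diels–Alder reaction, the C4 terminus of the diene bonding to the β-carbon of the propiolate and the ketene acetal carbon to the α-carbon; cycloadduct 10 then loses methoxytrimethylsilane from its ketal carbon and tautomerises to arene 11, whose remaining aryl silyl ether is methanolysed. The closest known reaction type is the cycloaddition of 1-alkoxy-1,3-bis(silyloxy)buta-1,3-dienes with acetylenic esters to give resorcylates and hydroxyphthalates. Ring A is closed by the intermolecular [4+2] itself, both new σ-bonds (C5–C6 and C4a–C8a) forming suprafacially on each partner, so no separate cyclisation mode is involved. No stereocentre is created that survives, because the two sp3 carbons of 10 become aromatic. The selectivity needed is regiochemical (ester on C4a next to the C8a oxygen, quaternary group on C6), and it is secured by the matched polarisation of the partners (largest HOMO coefficient at the diene terminus, largest LUMO coefficient at the propiolate β-carbon) and by the hindered terminus meeting only the unsubstituted, linear alkyne carbon. The 3Z geometry of 8 keeps the quaternary group outside the s-cis diene, which the cycloaddition requires.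

Step 6
Reactants: 12 methyl 2,4-dihydroxy-5-(2-methylbut-3-en-2-yl)benzoate
Product: 13 methyl 2,4-bis(tert-butyldimethylsilyloxy)-5-(2-methylbut-3-en-2-yl)benzoate
Conditions: t-BuMe2SiCl (excess), imidazole, DMF, 40 °C
Reagents that add atoms: tert-butyldimethylsilyl chloride, CC(C)(C)[Si](C)(C)Cl
Why: Silyl ether formation with a silyl chloride and imidazole should mask both phenols for the hydride and carbanion steps, with excess reagent and gentle heating compensating for the chelated 2-hydroxyl and the hindered 4-hydroxyl.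

Step 7
Reactants: 13 methyl 2,4-bis(tert-butyldimethylsilyloxy)-5-(2-methylbut-3-en-2-yl)benzoate
Product: 14 [2,4-bis(tert-butyldimethylsilyloxy)-5-(2-methylbut-3-en-2-yl)phenyl]methanol
Conditions: i-Bu2AlH, CH2Cl2, −78 °C; aq. KNaC4H4O6 (potassium sodium tartrate)
Reagents that add atoms: none
Why: Hydride reduction of the aryl ester by i-Bu2AlH at low temperature should give the benzylic alcohol while leaving aryl silyl ethers and the terminal alkene untouched.

Step 8
Reactants: 14 [2,4-bis(tert-butyldimethylsilyloxy)-5-(2-methylbut-3-en-2-yl)phenyl]methanol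
Product: 15 2,4-bis(tert-butyldimethylsilyloxy)-5-(2-methylbut-3-en-2-yl)benzaldehyde
Conditions: MnO2 (activated, excess), CH2Cl2, rt
Reagents that add atoms: none
Why: Oxidation of an electron-rich benzylic alcohol by MnO2 should stop cleanly at the aldehyde.

Step 9
Reactants: 16 nerol
Product: 17 [(2S,3R)-3-methyl-3-(4-methylpent-3-en-1-yl)oxiran-2-yl]methanol
Conditions: Ti(O-i-Pr)4 (10 mol%), L-(+)-diisopropyl tartrate (12 mol%), t-BuOOH, 4 Å molecular sieves, CH2Cl2, −20 °C
Reagents that add atoms: tert-butyl hydroperoxide, CC(C)(C)OO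
Why: In the Sharpless asymmetric epoxidation the titanium tartrate complex of L-(+)-tartrate should deliver oxygen to the face of the allylic alcohol that sets C2 as S, the Z geometry of nerol then fixing C3 as R with the hydroxymethyl group and the chain cis, and only the allylic olefin reacts.

Step 10
Reactants: 17 [(2S,3R)-3-methyl-3-(4-methylpent-3-en-1-yl)oxiran-2-yl]methanol
Product: 18 [(2S,3R)-3-{2-[(2R)-3,3-dimethyloxiran-2-yl]ethyl}-3-methyloxiran-2-yl]methanol
Conditions: D-fructose-derived Shi ketone (30 mol%), KHSO5 (as the triple salt 2KHSO5·KHSO4·K2SO4), K2CO3, Bu4NHSO4 (cat.), aq. Na2B4O7 buffer, MeCN/dimethoxymethane, 0 °C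
Reagents that add atoms: potassium peroxymonosulfate KHSO5, [K+].[O-]S(=O)(=O)OO
Why: In the Shi epoxidation the chiral dioxirane should attack the only remaining, trisubstituted olefin through a spiro transition state and set the new CH carbon as R under reagent control, independent of the remote oxirane.

Step 11
Reactants: 18 [(2S,3R)-3-{2-[(2R)-3,3-dimethyloxiran-2-yl]ethyl}-3-methyloxiran-2-yl]methanol
Product: 19 (2R,3R)-3-{2-[(2R)-3,3-dimethyloxiran-2-yl]ethyl}-2-(iodomethyl)-3-methyloxirane
Conditions: I2, PPh3, imidazole, CH2Cl2, 0 °C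
Reagents that add atoms: iodine, II
Why: The Appel-type iodination should convert the primary alcohol of the 2,3-epoxy alcohol into the iodide by SN2 at C1 without touching either oxirane or any stereocentre (the descriptor at C2 changes only through the priority of iodine).

Step 12
Reactants: 19 (2R,3R)-3-{2-[(2R)-3,3-dimethyloxiran-2-yl]ethyl}-2-(iodomethyl)-3-methyloxirane; 20 ethyl 2-[bis(2-methylphenoxy)phosphoryl]acetate
Product: 21 ethyl 2-[bis(2-methylphenoxy)phosphoryl]-3-[(2S,3R)-3-{2-[(2R)-3,3-dimethyloxiran-2-yl]ethyl}-3-methyloxiran-2-yl]propanoate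
Conditions: 20 (1.5 equiv), NaH (1.2 equiv), THF/DMF, 0 °C; then 19, 0 °C → rt
Reagents that add atoms: none
Why: SN2 C-alkylation of the sodium phosphonoacetate by the primary iodide should give 21, the excess of 20 keeping the less acidic product protonated so that its carbanion cannot open the neighbouring oxirane, and the new phosphorus-bearing centre is left uncontrolled because it becomes sp2 in step 13.

Step 13
Reactants: 15 2,4-bis(tert-butyldimethylsilyloxy)-5-(2-methylbut-3-en-2-yl)benzaldehyde; 21 ethyl 2-[bis(2-methylphenoxy)phosphoryl]-3-[(2S,3R)-3-{2-[(2R)-3,3-dimethyloxiran-2-yl]ethyl}-3-methyloxiran-2-yl]propanoate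
Product: 22 ethyl (2Z)-3-[2,4-bis(tert-butyldimethylsilyloxy)-5-(2-methylbut-3-en-2-yl)phenyl]-2-{[(2S,3R)-3-{2-[(2R)-3,3-dimethyloxiran-2-yl]ethyl}-3-methyloxiran-2-yl]methyl}prop-2-enoate
Conditions: KO-t-Bu, THF, −78 °C; then 15, −78 → −20 °C
Reagents that add atoms: none
Why: In the Ando variant of the Horner–Wadsworth–Emmons reaction the diaryl phosphonate makes oxaphosphetane collapse faster than equilibration, so the kinetic adduct should give the Z ester with aryl and ester cis as lactonisation requires, and the low temperature keeps the carbanion from attacking the oxirane.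

Step 14
Reactants: 22 ethyl (2Z)-3-[2,4-bis(tert-butyldimethylsilyloxy)-5-(2-methylbut-3-en-2-yl)phenyl]-2-{[(2S,3R)-3-{2-[(2R)-3,3-dimethyloxiran-2-yl]ethyl}-3-methyloxiran-2-yl]methyl}prop-2-enoate
Product: 24 3-{[(2S,3R)-3-{2-[(2R)-3,3-dimethyloxiran-2-yl]ethyl}-3-methyloxiran-2-yl]methyl}-7-hydroxy-6-(2-methylbut-3-en-2-yl)-2H-chromen-2-one, via desilylated Z-hydroxycinnamate 23 (not isolated)
Conditions: Bu4NF, THF, 0 °C → rt; then AcOH
Reagents that add atoms: none
Why: Fluoride should cleave both aryl silyl ethers, and the liberated 2-phenoxide, held cis to the ester, undergoes intramolecular transesterification (6-exo-trig lactonisation) to close the pyranone ring, both oxiranes being inert to fluoride at this temperature.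

**Compound list**

1 | methyl 3,3-dimethylpent-4-enoate | COC(=O)CC(C)(C)C=C | starting material
2 | 3,3-dimethylpent-4-enoic acid | OC(=O)CC(C)(C)C=C | intermediate
3 | potassium methyl malonate (potassium 3-methoxy-3-oxopropanoate) | COC(=O)CC(=O)[O-].[K+] | starting material
4 | 1-(1H-imidazol-1-yl)-3,3-dimethylpent-4-en-1-one | C=CC(C)(C)CC(=O)n1ccnc1 | intermediate (not isolated)
5 | 2-(methoxycarbonyl)-5,5-dimethyl-3-oxohept-6-enoic acid (present as its magnesium salt) | C=CC(C)(C)CC(=O)C(C(=O)O)C(=O)OC | intermediate (not isolated)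
6 | methyl 5,5-dimethyl-3-oxohept-6-enoate | C=CC(C)(C)CC(=O)CC(=O)OC | intermediate
7 | methyl 5,5-dimethyl-3-(trimethylsilyloxy)hepta-2,6-dienoate (E/Z mixture at C2=C3) | COC(=O)C=C(O[Si](C)(C)C)CC(C)(C)C=C | intermediate
8 | (1Z,3Z)-1-methoxy-5,5-dimethyl-1,3-bis(trimethylsilyloxy)hepta-1,3,6-triene | CO/C(O[Si](C)(C)C)=C/C(O[Si](C)(C)C)=C/C(C)(C)C=C | intermediate
9 | methyl propiolate (methyl prop-2-ynoate) | C#CC(=O)OC | starting material
10 | methyl 6-methoxy-3-(2-methylbut-3-en-2-yl)-4,6-bis(trimethylsilyloxy)cyclohexa-1,4-diene-1-carboxylate (stereoisomer mixture, both centres lost) | COC(=O)C1=CC(C(C)(C)C=C)C(O[Si](C)(C)C)=CC1(OC)O[Si](C)(C)C | intermediate (not isolated)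
11 | methyl 2-hydroxy-5-(2-methylbut-3-en-2-yl)-4-(trimethylsilyloxy)benzoate | COC(=O)c1cc(C(C)(C)C=C)c(O[Si](C)(C)C)cc1O | intermediate (not isolated)
12 | methyl 2,4-dihydroxy-5-(2-methylbut-3-en-2-yl)benzoate | COC(=O)c1cc(C(C)(C)C=C)c(O)cc1O | intermediate
13 | methyl 2,4-bis(tert-butyldimethylsilyloxy)-5-(2-methylbut-3-en-2-yl)benzoate | COC(=O)c1cc(C(C)(C)C=C)c(O[Si](C)(C)C(C)(C)C)cc1O[Si](C)(C)C(C)(C)C | intermediate
14 | [2,4-bis(tert-butyldimethylsilyloxy)-5-(2-methylbut-3-en-2-yl)phenyl]methanol | OCc1cc(C(C)(C)C=C)c(O[Si](C)(C)C(C)(C)C)cc1O[Si](C)(C)C(C)(C)C | intermediate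
15 | 2,4-bis(tert-butyldimethylsilyloxy)-5-(2-methylbut-3-en-2-yl)benzaldehyde | O=Cc1cc(C(C)(C)C=C)c(O[Si](C)(C)C(C)(C)C)cc1O[Si](C)(C)C(C)(C)C | intermediate
16 | nerol, (2Z)-3,7-dimethylocta-2,6-dien-1-ol | CC(C)=CCC/C(C)=C\CO | starting material
17 | [(2S,3R)-3-methyl-3-(4-methylpent-3-en-1-yl)oxiran-2-yl]methanol | OC[C@@H]1O[C@]1(C)CCC=C(C)C | intermediate
18 | [(2S,3R)-3-{2-[(2R)-3,3-dimethyloxiran-2-yl]ethyl}-3-methyloxiran-2-yl]methanol | OC[C@@H]1O[C@]1(C)CC[C@H]1OC1(C)C | intermediate
19 | (2R,3R)-3-{2-[(2R)-3,3-dimethyloxiran-2-yl]ethyl}-2-(iodomethyl)-3-methyloxirane | IC[C@@H]1O[C@]1(C)CC[C@H]1OC1(C)C | intermediate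
20 | ethyl 2-[bis(2-methylphenoxy)phosphoryl]acetate | CCOC(=O)CP(=O)(Oc1ccccc1C)Oc1ccccc1C | starting material
21 | ethyl 2-[bis(2-methylphenoxy)phosphoryl]-3-[(2S,3R)-3-{2-[(2R)-3,3-dimethyloxiran-2-yl]ethyl}-3-methyloxiran-2-yl]propanoate (both epimers at C2 of the propanoate) | CCOC(=O)C(C[C@@H]1O[C@]1(C)CC[C@H]1OC1(C)C)P(=O)(Oc1ccccc1C)Oc1ccccc1C | intermediate
22 | ethyl (2Z)-3-[2,4-bis(tert-butyldimethylsilyloxy)-5-(2-methylbut-3-en-2-yl)phenyl]-2-{[(2S,3R)-3-{2-[(2R)-3,3-dimethyloxiran-2-yl]ethyl}-3-methyloxiran-2-yl]methyl}prop-2-enoate | CCOC(=O)/C(C[C@@H]1O[C@]1(C)CC[C@H]1OC1(C)C)=C\c1cc(C(C)(C)C=C)c(O[Si](C)(C)C(C)(C)C)cc1O[Si](C)(C)C(C)(C)C | intermediate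
23 | ethyl (2Z)-3-[2,4-dihydroxy-5-(2-methylbut-3-en-2-yl)phenyl]-2-{[(2S,3R)-3-{2-[(2R)-3,3-dimethyloxiran-2-yl]ethyl}-3-methyloxiran-2-yl]methyl}prop-2-enoate (formed as its phenoxide) | CCOC(=O)/C(C[C@@H]1O[C@]1(C)CC[C@H]1OC1(C)C)=C\c1cc(C(C)(C)C=C)c(O)cc1O | intermediate (not isolated)
24 | 3-{[(2S,3R)-3-{2-[(2R)-3,3-dimethyloxiran-2-yl]ethyl}-3-methyloxiran-2-yl]methyl}-7-hydroxy-6-(2-methylbut-3-en-2-yl)-2H-chromen-2-one | C=CC(C)(C)c1cc2cc(C[C@@H]3O[C@]3(C)CC[C@H]3OC3(C)C)c(=O)oc2cc1O | target

**Step count**

Total: 14 steps. Longest linear sequence: 10 steps (steps 1–8, 13 and 14); the side-chain branch is steps 9–12.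

**Steps most likely to fail, with fallbacks**

Step 5. Bond formation at the diene terminus, which is flanked by a quaternary carbon, may be too slow, so that thermal decomposition and adventitious desilylation of the diene outrun the cycloaddition; a diene of 3E geometry would not react at all. The fallback sets out from methyl propiolate 9 and comes back at 12, the quaternary group being introduced after ring formation. Treating 9 with the commercial, unsubstituted 1-methoxy-1,3-bis(trimethylsilyloxy)buta-1,3-diene under the conditions of step 5 should give methyl 2,4-dihydroxybenzoate F1 (also purchasable). Alkylation of the non-chelated 4-hydroxyl with prenyl bromide and K2CO3 in acetone should give methyl 2-hydroxy-4-[(3-methylbut-2-en-1-yl)oxy]benzoate F2. An aromatic Claisen rearrangement (N,N-diethylaniline, about 190 °C) then transfers the allyl unit with inversion to the ortho carbon and gives 12. The price is regiochemical: migration to C3, between the two oxygens, competes and may dominate because of the chelated 2-hydroxyl, so the isomer has to be separated.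

Step 12. The phosphonate carbanion may attack iodine with fragmentation of the oxirane. Alternatively, after proton transfer, the carbanion of the product may open the adjacent oxirane to a cyclopropane instead of the iodide undergoing clean substitution. The fallback sets out from nerol 16 and comes back at 22; the proximal oxirane is introduced only after both carbon–carbon bonds are in place.
- Acetylation (Ac2O, pyridine) should give (2Z)-3,7-dimethylocta-2,6-dien-1-yl acetate F3.
- Shi epoxidation with the D-fructose-derived ketone should oxidise the distal olefin, the allylic acetate deactivating the other one, to give (2Z)-5-[(2R)-3,3-dimethyloxiran-2-yl]-3-methylpent-2-en-1-yl acetate F4.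
- Methanolysis (K2CO3, MeOH) should give (2Z)-5-[(2R)-3,3-dimethyloxiran-2-yl]-3-methylpent-2-en-1-ol F5.
- An Appel reaction (CBr4, PPh3) should give (3R)-3-[(3Z)-5-bromo-3-methylpent-3-en-1-yl]-2,2-dimethyloxirane F6.
- This allylic bromide should alkylate the sodium salt of 20 readily (NaH, THF) to give ethyl (4Z)-2-[bis(2-methylphenoxy)phosphoryl]-7-[(2R)-3,3-dimethyloxiran-2-yl]-5-methylhept-4-enoate F7.
- Olefination of 15 as in step 13 should give ethyl (2Z)-3-[2,4-bis(tert-butyldimethylsilyloxy)-5-(2-methylbut-3-en-2-yl)phenyl]-2-{(2Z)-5-[(2R)-3,3-dimethyloxiran-2-yl]-3-methylpent-2-en-1-yl}prop-2-enoate F8.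
- A second Shi epoxidation, now with the enantiomeric ketone (from L-sorbose), should oxidise the electron-rich Z-trisubstituted side-chain olefin in preference to the enoate and the vinyl group and give 22.

The proximal oxirane needs the opposite ketone enantiomer to the distal one, so the two oxidations cannot be merged. This path relies on reagent control at a Z-olefin and is expected to be less selective than the Sharpless step it replaces.

Step 13. Geometric selectivity may be poor with the α-branched phosphonate and the ortho-substituted, electron-rich aldehyde, leaving much of the material as the E ester, which cannot lactonise. The fallback sets out from 15 and 21 and comes back at 24; ring closure is moved from kinetic Z-olefination to photochemical isomerisation. The E isomer formed in the olefination, ethyl (2E)-3-[2,4-bis(tert-butyldimethylsilyloxy)-5-(2-methylbut-3-en-2-yl)phenyl]-2-{[(2S,3R)-3-{2-[(2R)-3,3-dimethyloxiran-2-yl]ethyl}-3-methyloxiran-2-yl]methyl}prop-2-enoate F9, is desilylated (Bu4NF, THF, then AcOH) to ethyl (2E)-3-[2,4-dihydroxy-5-(2-methylbut-3-en-2-yl)phenyl]-2-{[(2S,3R)-3-{2-[(2R)-3,3-dimethyloxiran-2-yl]ethyl}-3-methyloxiran-2-yl]methyl}prop-2-enoate F10. Irradiation of a dilute MeCN solution at 365 nm should isomerise the double bond, and the Z isomer lactonises spontaneously to 24. A Z/E mixture can be carried through together, since the Z part gives 24 directly on desilylation.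

**Further compounds**

F1 | step 5 | methyl 2,4-dihydroxybenzoate | COC(=O)c1ccc(O)cc1O
F2 | step 5 | methyl 2-hydroxy-4-[(3-methylbut-2-en-1-yl)oxy]benzoate | COC(=O)c1ccc(OCC=C(C)C)cc1O
F3 | step 12 | (2Z)-3,7-dimethylocta-2,6-dien-1-yl acetate | CC(C)=CCC/C(C)=C\COC(C)=O
F4 | step 12 | (2Z)-5-[(2R)-3,3-dimethyloxiran-2-yl]-3-methylpent-2-en-1-yl acetate | CC(=O)OC/C=C(C)\CC[C@H]1OC1(C)C
F5 | step 12 | (2Z)-5-[(2R)-3,3-dimethyloxiran-2-yl]-3-methylpent-2-en-1-ol | OC/C=C(C)\CC[C@H]1OC1(C)C
F6 | step 12 | (3R)-3-[(3Z)-5-bromo-3-methylpent-3-en-1-yl]-2,2-dimethyloxirane | BrC/C=C(C)\CC[C@H]1OC1(C)C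
F7 | step 12 | ethyl (4Z)-2-[bis(2-methylphenoxy)phosphoryl]-7-[(2R)-3,3-dimethyloxiran-2-yl]-5-methylhept-4-enoate | CCOC(=O)C(C/C=C(C)\CC[C@H]1OC1(C)C)P(=O)(Oc1ccccc1C)Oc1ccccc1C
F8 | step 12 | ethyl (2Z)-3-[2,4-bis(tert-butyldimethylsilyloxy)-5-(2-methylbut-3-en-2-yl)phenyl]-2-{(2Z)-5-[(2R)-3,3-dimethyloxiran-2-yl]-3-methylpent-2-en-1-yl}prop-2-enoate | CCOC(=O)/C(C/C=C(C)\CC[C@H]1OC1(C)C)=C\c1cc(C(C)(C)C=C)c(O[Si](C)(C)C(C)(C)C)cc1O[Si](C)(C)C(C)(C)C
F9 | step 13 | ethyl (2E)-3-[2,4-bis(tert-butyldimethylsilyloxy)-5-(2-methylbut-3-en-2-yl)phenyl]-2-{[(2S,3R)-3-{2-[(2R)-3,3-dimethyloxiran-2-yl]ethyl}-3-methyloxiran-2-yl]methyl}prop-2-enoate | CCOC(=O)/C(C[C@@H]1O[C@]1(C)CC[C@H]1OC1(C)C)=C/c1cc(C(C)(C)C=C)c(O[Si](C)(C)C(C)(C)C)cc1O[Si](C)(C)C(C)(C)C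
F10 | step 13 | ethyl (2E)-3-[2,4-dihydroxy-5-(2-methylbut-3-en-2-yl)phenyl]-2-{[(2S,3R)-3-{2-[(2R)-3,3-dimethyloxiran-2-yl]ethyl}-3-methyloxiran-2-yl]methyl}prop-2-enoate | CCOC(=O)/C(C[C@@H]1O[C@]1(C)CC[C@H]1OC1(C)C)=C/c1cc(C(C)(C)C=C)c(O)cc1O
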